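**Retrosynthetic overview**
1. The 20-membered ring is closed last, at C7–C8, by a copper-mediated intramolecular Stille-type coupling of a (Z)-vinylstannane with a (Z)-vinyl iodide; the C5 ketone is unveiled only afterwards (MnO2) so that the labile C4 centre never sees base.
2. The seco-ester comes from Yamaguchi esterification of the C19 alcohol of fragment BC (C8–C24) with the fragment A acid (C1–C7: Duboudin carbomagnesiation, Evans aldol, Still–Gennari olefination).
3. Fragment BC comes from opening the δ-lactone fragment C (C15–C24: Evans aldol, Claisen, 1,3-anti reduction) with the lithium acetylide of epoxy-diyne fragment B (C8–C14: Sharpless epoxidation, triflate alkynylation); then Noyori reduction (C15), O-methylation, Shi epoxidation, Lindlar and diimide reductions.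
4. Ring order: C11–C12 epoxide (fragment B), then C22–C23 epoxide (after union of B and C), then the macrolactone (C7–C8 closure).

Numbering used: C1 = lactone carbonyl, running through the ring to C19 (carries the lactone oxygen); C20–C24 = side chain. Target descriptors: 2Z,4S,6Z,8Z,11R,12R,13Z,15S,17R,18R,19R,20E,22R,23R.
Assumption: the geometrically pure (2E)-isomer of 3-methylpent-2-en-4-yn-1-ol is purchased.

**Fragment C (C15–C24)**

Step 1
Reactants: 1 (4S)-4-benzyl-3-propanoyl-1,3-oxazolidin-2-one; 2 (2E,4E)-hexa-2,4-dienal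
Product: 5 (4S)-4-benzyl-3-[(2S,3R,4E,6E)-3-hydroxy-2-methylocta-4,6-dienoyl]-1,3-oxazolidin-2-one, via dibutylboron Z-enolate 3 (not isolated), via dibutylboron aldolate 4 (not isolated)
Conditions: Bu2BOTf, Et3N, CH2Cl2, 0 °C; then 2, −78 → 0 °C; pH 7 buffer, MeOH, H2O2
Reagents that add atoms: none
Why: Evans syn-aldol reaction, in which the Z-boron enolate reacts through a Zimmerman–Traxler chair whose face is fixed by the (S)-benzyl auxiliary, setting C18 and C19 (18,19-syn).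

Step 2
Reactants: 5 (4S)-4-benzyl-3-[(2S,3R,4E,6E)-3-hydroxy-2-methylocta-4,6-dienoyl]-1,3-oxazolidin-2-one
Product: 6 (2S,3R,4E,6E)-3-hydroxy-N-methoxy-N,2-dimethylocta-4,6-dienamide
Conditions: MeNHOMe·HCl, AlMe3, CH2Cl2, −20 → 0 °C
Reagents that add atoms: N,O-dimethylhydroxylamine hydrochloride (CNOC.Cl)
Why: Weinreb transamidation by the aluminium amide, assisted by the free β-hydroxyl, releases the auxiliary without touching the α-stereocentre.

Step 3
Reactants: 6 (2S,3R,4E,6E)-3-hydroxy-N-methoxy-N,2-dimethylocta-4,6-dienamide; 7 ethyl acetate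
Product: 10 ethyl (4S,5R,6E,8E)-5-hydroxy-4-methyl-3-oxodeca-6,8-dienoate, via lithium enolate 8 (not isolated), via chelated tetrahedral adduct 9 (not isolated)
Conditions: 7, LiN(i-Pr)2 (4 equiv), THF, −78 °C; then 6, −78 → −40 °C; NH4Cl aq.
Reagents that add atoms: none
Why: Claisen-type acylation of the ester enolate by the Weinreb amide, whose chelated adduct collapses only on work-up, so the β-keto ester forms without over-addition.

Step 4
Reactants: 10 ethyl (4S,5R,6E,8E)-5-hydroxy-4-methyl-3-oxodeca-6,8-dienoate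
Product: 11 ethyl (3R,4R,5R,6E,8E)-3,5-dihydroxy-4-methyldeca-6,8-dienoate
Conditions: Me4NBH(OAc)3, MeCN/AcOH (1:1), −30 °C
Reagents that add atoms: none
Why: Evans–Saksena hydroxyl-directed reduction, in which the C19 alkoxide binds boron and delivers hydride intramolecularly to give the 1,3-anti diol, setting C17 (R).

Step 5
Reactants: 11 ethyl (3R,4R,5R,6E,8E)-3,5-dihydroxy-4-methyldeca-6,8-dienoate
Product: 12 (4R,5R,6R)-4-hydroxy-5-methyl-6-[(1E,3E)-penta-1,3-dien-1-yl]oxan-2-one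
Conditions: PPTS (cat.), CH2Cl2, rt
Reagents that add atoms: none
Why: Acid-catalysed lactonisation, possible only through the δ-hydroxyl (C19), which ties up C19–O and leaves C17–OH as the only free hydroxyl.

Step 6
Reactants: 12 (4R,5R,6R)-4-hydroxy-5-methyl-6-[(1E,3E)-penta-1,3-dien-1-yl]oxan-2-one
Product: 13 (4R,5S,6R)-4-[(tert-butyldimethylsilyl)oxy]-5-methyl-6-[(1E,3E)-penta-1,3-dien-1-yl]oxan-2-one
Conditions: t-BuMe2SiCl, imidazole, DMF, rt
Reagents that add atoms: tert-butyldimethylsilyl chloride (CC(C)(C)[Si](C)(C)Cl)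
Why: Silyl ether formation on the only free hydroxyl (C17) under conditions too mild for β-elimination of the lactone.

**Fragment B (C8–C14)**

Step 7
Reactants: 14 (2E)-3-methylpent-2-en-4-yn-1-ol
Product: 17 (2E)-3-methyl-5-(trimethylsilyl)pent-2-en-4-yn-1-ol, via bis(bromomagnesium) alkoxide acetylide 15 (not isolated), via C,O-bis(trimethylsilyl) intermediate 16 (not isolated)
Conditions: EtMgBr (2.2 equiv), THF, 0 °C → rt; Me3SiCl; then 1 M HCl aq.
Reagents that add atoms: chlorotrimethylsilane (C[Si](C)(C)Cl)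
Why: Double deprotonation and silylation followed by hydrolysis of the labile O–Si bond leaves the C-silylated alkyne (alkyne protection).

Step 8
Reactants: 17 (2E)-3-methyl-5-(trimethylsilyl)pent-2-en-4-yn-1-ol
Product: 18 [(2R,3R)-3-methyl-3-[(trimethylsilyl)ethynyl]oxiran-2-yl]methanol
Conditions: Ti(OiPr)4 (10 mol %), D-(−)-diethyl tartrate (12 mol %), t-BuOOH, 4 Å MS, CH2Cl2, −20 °C
Reagents that add atoms: tert-butyl hydroperoxide (CC(C)(C)OO)
Why: Sharpless asymmetric epoxidation, in which the D-(−)-tartrate titanium complex delivers oxygen to the face that gives the (11R,12R) epoxide, the trans relation of C10 and C13 coming from the E-olefin.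

Step 9
Reactants: 18 [(2R,3R)-3-methyl-3-[(trimethylsilyl)ethynyl]oxiran-2-yl]methanol
Product: 19 [(2R,3R)-3-methyl-3-[(trimethylsilyl)ethynyl]oxiran-2-yl]methyl trifluoromethanesulfonate
Conditions: Tf2O, 2,6-lutidine, CH2Cl2, −78 °C (used at once)
Reagents that add atoms: trifluoromethanesulfonic anhydride (O=S(=O)(OS(=O)(=O)C(F)(F)F)C(F)(F)F)
Why: O-sulfonylation turns the primary hydroxyl into a leaving group reactive enough for displacement at −78 °C.

Step 10
Reactants: 19 [(2R,3R)-3-methyl-3-[(trimethylsilyl)ethynyl]oxiran-2-yl]methyl trifluoromethanesulfonate; 20 ethynyltri(propan-2-yl)silane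
Product: 22 (2R,3R)-2-methyl-3-[3-(triisopropylsilyl)prop-2-yn-1-yl]-2-[(trimethylsilyl)ethynyl]oxirane, via lithium triisopropylsilylacetylide 21 (not isolated)
Conditions: 20, n-BuLi, THF, −78 °C; then 19, DMPU, −78 → −30 °C
Reagents that add atoms: none
Why: SN2 alkylation of the lithium acetylide by the primary triflate, which in the absence of a Lewis acid leaves the epoxide and its stereocentres untouched.

Step 11
Reactants: 22 (2R,3R)-2-methyl-3-[3-(triisopropylsilyl)prop-2-yn-1-yl]-2-[(trimethylsilyl)ethynyl]oxirane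
Product: 23 (2R,3R)-2-ethynyl-2-methyl-3-[3-(triisopropylsilyl)prop-2-yn-1-yl]oxirane
Conditions: K2CO3, MeOH, 0 °C → rt
Reagents that add atoms: none
Why: Base-catalysed methanolysis (protodesilylation) cleaves the C–SiMe3 bond while the bulky C–Si(i-Pr)3 bond survives.

**Union of B and C, elaboration to fragment BC**

Step 12
Reactants: 23 (2R,3R)-2-ethynyl-2-methyl-3-[3-(triisopropylsilyl)prop-2-yn-1-yl]oxirane; 13 (4R,5S,6R)-4-[(tert-butyldimethylsilyl)oxy]-5-methyl-6-[(1E,3E)-penta-1,3-dien-1-yl]oxan-2-one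
Product: 26 (5R,6S,7R,8E,10E)-5-[(tert-butyldimethylsilyl)oxy]-7-hydroxy-6-methyl-1-{(2R,3R)-2-methyl-3-[3-(triisopropylsilyl)prop-2-yn-1-yl]oxiran-2-yl}dodeca-8,10-dien-1-yn-3-one, via lithium acetylide 24 (not isolated), via lithium hemiketal alkoxide 25 (not isolated)
Conditions: 23, n-BuLi, THF, −78 °C; then 13, −78 °C; NH4Cl aq.
Reagents that add atoms: none
Why: Acetylide addition to the lactone carbonyl stops at the hemiketal alkoxide at −78 °C, which opens on work-up to the ynone and frees C19–OH (nucleophilic acyl substitution).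

Step 13
Reactants: 26 (the C19 hydroxy ynone from step 12)
Product: 27 (5R,6S,7R,8E,10E)-5-[(tert-butyldimethylsilyl)oxy]-6-methyl-1-{(2R,3R)-2-methyl-3-[3-(triisopropylsilyl)prop-2-yn-1-yl]oxiran-2-yl}-3-oxododeca-8,10-dien-1-yn-7-yl acetate
Conditions: Ac2O, pyridine, DMAP (cat.), CH2Cl2, 0 °C
Reagents that add atoms: acetic anhydride (CC(=O)OC(C)=O)
Why: DMAP-catalysed acylation traps the open-chain form of the hydroxy ketone and protects C19–OH with a group removable later by mild base.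

Step 14
Reactants: 27 (the C19 acetate ynone from step 13)
Product: 28 (3S,5R,6S,7R,8E,10E)-5-[(tert-butyldimethylsilyl)oxy]-3-hydroxy-6-methyl-1-{(2R,3R)-2-methyl-3-[3-(triisopropylsilyl)prop-2-yn-1-yl]oxiran-2-yl}dodeca-8,10-dien-1-yn-7-yl acetate
Conditions: Ru[(S,S)-TsDPEN](p-cymene) (5 mol %, preformed amido complex), i-PrOH, rt
Reagents that add atoms: none
Why: Noyori asymmetric transfer hydrogenation of the ynone, in which the (S,S)-ligand places the alkynyl group next to the arene and gives the (15S) propargylic alcohol under catalyst control.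

Step 15
Reactants: 28 (the C15 propargylic alcohol from step 14)
Product: 29 (3S,5R,6S,7R,8E,10E)-5-[(tert-butyldimethylsilyl)oxy]-3-methoxy-6-methyl-1-{(2R,3R)-2-methyl-3-[3-(triisopropylsilyl)prop-2-yn-1-yl]oxiran-2-yl}dodeca-8,10-dien-1-yn-7-yl acetate
Conditions: MeI, Ag2O, 4 Å MS, MeCN, 40 °C, dark
Reagents that add atoms: iodomethane (CI)
Why: Purdie O-methylation proceeds without a free alkoxide, so neither silyl nor acetyl migration nor epoxide opening occurs and C15 keeps its configuration.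

Step 16
Reactants: 29 (the C15 methyl ether from step 15)
Product: 30 (1E,3R,4S,5R,7S)-5-[(tert-butyldimethylsilyl)oxy]-7-methoxy-4-methyl-1-[(2R,3R)-3-methyloxiran-2-yl]-9-{(2R,3R)-2-methyl-3-[3-(triisopropylsilyl)prop-2-yn-1-yl]oxiran-2-yl}non-1-en-8-yn-3-yl acetate
Conditions: D-fructose-derived Shi ketone (0.4 equiv), KHSO5 (as 2KHSO5·KHSO4·K2SO4), K2CO3, Bu4NHSO4, Na2B4O7 buffer, MeCN/CH2(OMe)2/H2O, 0 °C
Reagents that add atoms: potassium peroxymonosulfate ([K+].[O-]S(=O)(=O)OO)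
Why: Shi asymmetric epoxidation, in which the chiral dioxirane attacks the electron-richer trans olefin distal to the allylic acetate and, by analogy with (R,R)-trans-β-methylstyrene oxide, gives the (22R,23R) epoxide.

Step 17
Reactants: 30 (the bis-epoxide alkyne from step 16)
Product: 31 (1E,3R,4S,5R,7S,8Z)-5-[(tert-butyldimethylsilyl)oxy]-7-methoxy-4-methyl-1-[(2R,3R)-3-methyloxiran-2-yl]-9-{(2R,3R)-2-methyl-3-[3-(triisopropylsilyl)prop-2-yn-1-yl]oxiran-2-yl}nona-1,8-dien-3-yl acetate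
Conditions: H2 (1 atm), Pd/CaCO3 poisoned with Pb(OAc)2, quinoline, EtOAc, rt
Reagents that add atoms: none
Why: Lindlar semihydrogenation adds H2 syn to the internal alkyne to give the 13Z olefin, while the silyl-capped alkyne is too hindered to reduce.

Step 18
Reactants: 31 (the 13Z olefin from step 17)
Product: 33 (1E,3R,4S,5R,7S,8Z)-5-[(tert-butyldimethylsilyl)oxy]-9-[(2R,3R)-3-(3-iodoprop-2-yn-1-yl)-2-methyloxiran-2-yl]-7-methoxy-4-methyl-1-[(2R,3R)-3-methyloxiran-2-yl]nona-1,8-dien-3-yl acetate, via silver acetylide 32 (not isolated)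
Conditions: AgF, N-iodosuccinimide, MeCN, rt, dark
Reagents that add atoms: N-iodosuccinimide (O=C1CCC(=O)N1I)
Why: Fluoride-induced C-desilylation gives the silver acetylide, which is iodinated in situ (electrophilic iododemetalation) under neutral conditions.

Step 19
Reactants: 33 (the iodoalkyne from step 18)
Product: 34 (1E,3R,4S,5R,7S,8Z)-5-[(tert-butyldimethylsilyl)oxy]-9-{(2R,3R)-3-[(2Z)-3-iodoprop-2-en-1-yl]-2-methyloxiran-2-yl}-7-methoxy-4-methyl-1-[(2R,3R)-3-methyloxiran-2-yl]nona-1,8-dien-3-yl acetate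
Conditions: 2-nitrobenzenesulfonyl hydrazide, Et3N, THF/i-PrOH, rt
Reagents that add atoms: none
Why: Diimide reduction transfers H2 syn to the polarised iodoalkyne much faster than to the olefins, giving the (8Z)-vinyl iodide.

Step 20
Reactants: 34 (the Z-vinyl iodide acetate from step 19)
Product: 35 (1E,3R,4S,5R,7S,8Z)-5-[(tert-butyldimethylsilyl)oxy]-9-{(2R,3R)-3-[(2Z)-3-iodoprop-2-en-1-yl]-2-methyloxiran-2-yl}-7-methoxy-4-methyl-1-[(2R,3R)-3-methyloxiran-2-yl]nona-1,8-dien-3-ol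
Conditions: K2CO3, MeOH, 0 °C → rt
Reagents that add atoms: none
Why: Base-catalysed transesterification removes the only ester and frees C19–OH without acid, so both vinyl epoxides survive.

**Fragment A (C1–C7)**

Step 21
Reactants: 36 prop-2-yn-1-ol
Product: 39 (2Z)-3-iodo-2-methylprop-2-en-1-ol, via bromomagnesium propargyl alkoxide 37 (not isolated), via oxamagnesacycle 38 (not isolated)
Conditions: MeMgBr (2.5 equiv), CuI (10 mol %), Et2O/THF, −10 °C → rt; then I2, −10 °C; NH4Cl aq.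
Reagents that add atoms: methylmagnesium bromide (C[Mg]Br); iodine (II)
Why: Duboudin copper-catalysed anti-carbomagnesiation, directed by the alkoxide, gives a five-membered vinylmagnesium chelate whose iodinolysis with retention places iodine cis to CH2OH.

Step 22
Reactants: 39 (2Z)-3-iodo-2-methylprop-2-en-1-ol
Product: 41 (2Z)-2-methyl-3-(tributylstannyl)prop-2-en-1-ol, via dilithio species 40 (not isolated)
Conditions: t-BuLi (3.1 equiv), Et2O, −78 °C; then Bu3SnCl, −78 → 0 °C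
Reagents that add atoms: tributyltin chloride (CCCC[Sn](Cl)(CCCC)CCCC)
Why: Iodine–lithium exchange on the lithium alkoxide and stannylation of the vinyllithium both proceed with retention of olefin geometry.

Step 23
Reactants: 41 (2Z)-2-methyl-3-(tributylstannyl)prop-2-en-1-ol
Product: 42 (2Z)-2-methyl-3-(tributylstannyl)prop-2-enal
Conditions: MnO2, CH2Cl2, rt
Reagents that add atoms: none
Why: Neutral allylic oxidation by MnO2 gives the enal without protodestannylation or Z/E isomerisation.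

Step 24
Reactants: 42 (2Z)-2-methyl-3-(tributylstannyl)prop-2-enal; 43 (4R)-4-benzyl-3-propanoyl-1,3-oxazolidin-2-one
Product: 46 (4R)-4-benzyl-3-[(2R,3R,4Z)-3-hydroxy-2,4-dimethyl-5-(tributylstannyl)pent-4-enoyl]-1,3-oxazolidin-2-one, via dibutylboron Z-enolate 44 (not isolated), via dibutylboron aldolate 45 (not isolated)
Conditions: 43, Bu2BOTf, Et3N, CH2Cl2, 0 °C; then 42, −78 → 0 °C; pH 7 buffer, MeOH, H2O2
Reagents that add atoms: none
Why: Evans syn-aldol reaction under control of the (R)-benzyl auxiliary sets the C4 methyl centre (and the temporary C5 carbinol) through the Zimmerman–Traxler chair.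

Step 25
Reactants: 46 (the stannyl aldol adduct from step 24)
Product: 47 (4R)-4-benzyl-3-[(2R,3R,4Z)-2,4-dimethyl-3-[(triethylsilyl)oxy]-5-(tributylstannyl)pent-4-enoyl]-1,3-oxazolidin-2-one
Conditions: Et3SiCl, imidazole, DMF, 0 °C → rt
Reagents that add atoms: chlorotriethylsilane (CC[Si](Cl)(CC)CC)
Why: Silyl ether formation under buffered conditions protects the C5 hydroxyl without protodestannylation.

Step 26
Reactants: 47 (the triethylsilyl ether from step 25)
Product: 48 (2S,3R,4Z)-2,4-dimethyl-3-[(triethylsilyl)oxy]-5-(tributylstannyl)pent-4-en-1-ol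
Conditions: LiBH4, MeOH (1 equiv), Et2O, 0 °C; NaOH aq.
Reagents that add atoms: none
Why: Reductive cleavage of the imide by LiBH4 at the exocyclic carbonyl gives the primary alcohol and the recoverable auxiliary without epimerisation.

Step 27
Reactants: 48 (2S,3R,4Z)-2,4-dimethyl-3-[(triethylsilyl)oxy]-5-(tributylstannyl)pent-4-en-1-ol
Product: 49 (2R,3R,4Z)-2,4-dimethyl-3-[(triethylsilyl)oxy]-5-(tributylstannyl)pent-4-enal
Conditions: Dess–Martin periodinane, NaHCO3, CH2Cl2, 0 °C → rt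
Reagents that add atoms: none
Why: Buffered Dess–Martin oxidation gives the α-chiral aldehyde without epimerisation or acid-induced loss of tin.

Step 28
Reactants: 49 (2R,3R,4Z)-2,4-dimethyl-3-[(triethylsilyl)oxy]-5-(tributylstannyl)pent-4-enal; 50 methyl 2-[bis(2,2,2-trifluoroethoxy)phosphoryl]propanoate
Product: 52 methyl (2Z,4S,5R,6Z)-2,4,6-trimethyl-5-[(triethylsilyl)oxy]-7-(tributylstannyl)hepta-2,6-dienoate, via potassium phosphonate carbanion 51 (not isolated)
Conditions: 50, KN(SiMe3)2, 18-crown-6, THF, −78 °C; then 49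
Reagents that add atoms: none
Why: Still–Gennari olefination, in which the electron-poor phosphonate and the dissociated potassium counter-ion make elimination faster than equilibration and give the (2Z)-trisubstituted enoate.

Step 29
Reactants: 52 (the methyl ester from step 28)
Product: 54 (2Z,4S,5R,6Z)-2,4,6-trimethyl-5-[(triethylsilyl)oxy]-7-(tributylstannyl)hepta-2,6-dienoic acid, via trimethylstannyl ester 53 (not isolated)
Conditions: Me3SnOH, ClCH2CH2Cl, 80 °C; then 0.01 M KHSO4 aq.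
Reagents that add atoms: trimethyltin hydroxide (C[Sn](C)(C)O)
Why: Me3SnOH-mediated ester hydrolysis is near-neutral, so the silyl ether, the vinylstannane and both Z-olefins survive.

**Endgame**

Step 30
Reactants: 54 (the fragment A acid from step 29); 35 (the fragment BC alcohol from step 20)
Product: 56 (1E,3R,4S,5R,7S,8Z)-5-[(tert-butyldimethylsilyl)oxy]-9-{(2R,3R)-3-[(2Z)-3-iodoprop-2-en-1-yl]-2-methyloxiran-2-yl}-7-methoxy-4-methyl-1-[(2R,3R)-3-methyloxiran-2-yl]nona-1,8-dien-3-yl (2Z,4S,5R,6Z)-2,4,6-trimethyl-5-[(triethylsilyl)oxy]-7-(tributylstannyl)hepta-2,6-dienoate, via mixed anhydride 55 (not isolated)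
Conditions: 54 (1.5 equiv), 2,4,6-trichlorobenzoyl chloride, Et3N, toluene, rt; then 35, DMAP, toluene, rt
Reagents that add atoms: none
Why: Yamaguchi esterification through the mixed anhydride and the acylpyridinium acylates the hindered C19 alcohol at room temperature, where the (2Z)-2-methyl enoate does not isomerise.

Step 31
Reactants: 56 (the seco-ester from step 30)
Product: 58 20-membered macrolactone: C5 carbinol form of the target carrying 5-OSiEt3 and 17-OSiMe2t-Bu (2Z,4S,5R,6Z,8Z,11R,12R,13Z,15S,17R,18S,19R,20E,22R,23R), via vinylcopper species 57 (not isolated)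
Conditions: CuO2C(2-C4H3S) (copper thiophene-2-carboxylate, 10 equiv), NMP, 0.002 M, 0 °C → rt
Reagents that add atoms: none
Why: Copper-mediated Stille-type macrocyclisation (Liebeskind coupling), in which tin-to-copper transmetalation and coupling with the vinyl iodide both retain geometry to give the (6Z,8Z)-diene, and the absence of palladium spares the vinyl epoxides and the allylic ester.

Step 32
Reactants: 58 (the bis-silyl macrolactone from step 31)
Product: 59 macrocyclic 5,17-diol: (5R)-C5 carbinol form of the target (all other centres as in the target)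
Conditions: (Me2N)3S[Me3SiF2], DMF/H2O, 0 °C → rt
Reagents that add atoms: none
Why: Fluoride-mediated desilylation under near-neutral conditions removes both silyl ethers without opening the epoxides or moving the C19 acyl group.

Step 33
Reactants: 59 (the macrocyclic diol from step 32)
Product: 60 target CNP0173711.1
Conditions: MnO2 (activated, excess), CH2Cl2, rt
Reagents that add atoms: none
Why: Chemoselective allylic oxidation by MnO2 converts only the dienylic C5 carbinol into the dienone, leaves the saturated C17–OH alone, and is neutral so the now-acidic C4 centre is not epimerised.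

**Compound list**
1 | (4S)-4-benzyl-3-propanoyl-1,3-oxazolidin-2-one | CCC(=O)N1[C@@H](Cc2ccccc2)COC1=O | starting material
2 | (2E,4E)-hexa-2,4-dienal | C/C=C/C=C/C=O | starting material
3 | dibutylboron Z-enolate of 1 | CCCCB(CCCC)O/C(=C\C)N1[C@@H](Cc2ccccc2)COC1=O | intermediate
4 | dibutylboron aldolate of 5 | CCCCB(CCCC)O[C@H](/C=C/C=C/C)[C@H](C)C(=O)N1[C@@H](Cc2ccccc2)COC1=O | intermediate
5 | (4S)-4-benzyl-3-[(2S,3R,4E,6E)-3-hydroxy-2-methylocta-4,6-dienoyl]-1,3-oxazolidin-2-one | O[C@H](/C=C/C=C/C)[C@H](C)C(=O)N1[C@@H](Cc2ccccc2)COC1=O | intermediate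
6 | (2S,3R,4E,6E)-3-hydroxy-N-methoxy-N,2-dimethylocta-4,6-dienamide | O[C@H](/C=C/C=C/C)[C@H](C)C(=O)N(C)OC | intermediate
7 | ethyl acetate | CCOC(C)=O | starting material
8 | lithium enolate of ethyl acetate | C=C(O[Li])OCC | intermediate
9 | chelated tetrahedral adduct of 8 and 6 | [Li]O[C@H](/C=C/C=C/C)[C@H](C)C(O[Li])(CC(=O)OCC)N(C)OC | intermediate
10 | ethyl (4S,5R,6E,8E)-5-hydroxy-4-methyl-3-oxodeca-6,8-dienoate | O[C@H](/C=C/C=C/C)[C@H](C)C(=O)CC(=O)OCC | intermediate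
11 | ethyl (3R,4R,5R,6E,8E)-3,5-dihydroxy-4-methyldeca-6,8-dienoate | O[C@H](/C=C/C=C/C)[C@H](C)[C@H](O)CC(=O)OCC | intermediate
12 | (4R,5R,6R)-4-hydroxy-5-methyl-6-[(1E,3E)-penta-1,3-dien-1-yl]oxan-2-one | O1[C@H](/C=C/C=C/C)[C@H](C)[C@H](O)CC1=O | intermediate
13 | (4R,5S,6R)-4-[(tert-butyldimethylsilyl)oxy]-5-methyl-6-[(1E,3E)-penta-1,3-dien-1-yl]oxan-2-one (fragment C) | O1[C@H](/C=C/C=C/C)[C@H](C)[C@H](O[Si](C)(C)C(C)(C)C)CC1=O | intermediate
14 | (2E)-3-methylpent-2-en-4-yn-1-ol | C#C/C(C)=C/CO | starting material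
15 | bis(bromomagnesium) alkoxide acetylide of 14 | Br[Mg]C#C/C(C)=C/CO[Mg]Br | intermediate
16 | C,O-bis(trimethylsilyl) derivative of 14 | C[Si](C)(C)C#C/C(C)=C/CO[Si](C)(C)C | intermediate
17 | (2E)-3-methyl-5-(trimethylsilyl)pent-2-en-4-yn-1-ol | C[Si](C)(C)C#C/C(C)=C/CO | intermediate
18 | [(2R,3R)-3-methyl-3-[(trimethylsilyl)ethynyl]oxiran-2-yl]methanol | C[Si](C)(C)C#C[C@@]1(C)O[C@@H]1CO | intermediate
19 | [(2R,3R)-3-methyl-3-[(trimethylsilyl)ethynyl]oxiran-2-yl]methyl trifluoromethanesulfonate | C[Si](C)(C)C#C[C@@]1(C)O[C@@H]1COS(=O)(=O)C(F)(F)F | intermediate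
20 | ethynyltri(propan-2-yl)silane | C#C[Si](C(C)C)(C(C)C)C(C)C | starting material
21 | lithium (triisopropylsilyl)acetylide | [Li]C#C[Si](C(C)C)(C(C)C)C(C)C | intermediate
22 | (2R,3R)-2-methyl-3-[3-(triisopropylsilyl)prop-2-yn-1-yl]-2-[(trimethylsilyl)ethynyl]oxirane | C[Si](C)(C)C#C[C@@]1(C)O[C@@H]1CC#C[Si](C(C)C)(C(C)C)C(C)C | intermediate
23 | (2R,3R)-2-ethynyl-2-methyl-3-[3-(triisopropylsilyl)prop-2-yn-1-yl]oxirane (fragment B) | C#C[C@@]1(C)O[C@@H]1CC#C[Si](C(C)C)(C(C)C)C(C)C | intermediate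
24 | lithium acetylide of 23 | [Li]C#C[C@@]1(C)O[C@@H]1CC#C[Si](C(C)C)(C(C)C)C(C)C | intermediate
25 | lithium hemiketal alkoxide from 24 and 13 | O1[C@H](/C=C/C=C/C)[C@H](C)[C@H](O[Si](C)(C)C(C)(C)C)CC1(O[Li])C#C[C@@]2(C)O[C@@H]2CC#C[Si](C(C)C)(C(C)C)C(C)C | intermediate
26 | (5R,6S,7R,8E,10E)-5-[(tert-butyldimethylsilyl)oxy]-7-hydroxy-6-methyl-1-{(2R,3R)-2-methyl-3-[3-(triisopropylsilyl)prop-2-yn-1-yl]oxiran-2-yl}dodeca-8,10-dien-1-yn-3-one | O[C@H](/C=C/C=C/C)[C@H](C)[C@H](O[Si](C)(C)C(C)(C)C)CC(=O)C#C[C@@]1(C)O[C@@H]1CC#C[Si](C(C)C)(C(C)C)C(C)C | intermediate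
27 | C19 acetate of 26 | CC(=O)O[C@H](/C=C/C=C/C)[C@H](C)[C@H](O[Si](C)(C)C(C)(C)C)CC(=O)C#C[C@@]1(C)O[C@@H]1CC#C[Si](C(C)C)(C(C)C)C(C)C | intermediate
28 | (15S)-propargylic alcohol from 27 | CC(=O)O[C@H](/C=C/C=C/C)[C@H](C)[C@H](O[Si](C)(C)C(C)(C)C)C[C@H](O)C#C[C@@]1(C)O[C@@H]1CC#C[Si](C(C)C)(C(C)C)C(C)C | intermediate
29 | C15 methyl ether of 28 | CC(=O)O[C@H](/C=C/C=C/C)[C@H](C)[C@H](O[Si](C)(C)C(C)(C)C)C[C@H](OC)C#C[C@@]1(C)O[C@@H]1CC#C[Si](C(C)C)(C(C)C)C(C)C | intermediate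
30 | (22R,23R)-epoxide of 29 (non-1-en-8-yn-3-yl acetate of step 16) | CC(=O)O[C@H](/C=C/[C@H]2O[C@@H]2C)[C@H](C)[C@H](O[Si](C)(C)C(C)(C)C)C[C@H](OC)C#C[C@@]1(C)O[C@@H]1CC#C[Si](C(C)C)(C(C)C)C(C)C | intermediate
31 | (13Z)-olefin from 30 | CC(=O)O[C@H](/C=C/[C@H]2O[C@@H]2C)[C@H](C)[C@H](O[Si](C)(C)C(C)(C)C)C[C@H](OC)/C=C\[C@@]1(C)O[C@@H]1CC#C[Si](C(C)C)(C(C)C)C(C)C | intermediate
32 | silver acetylide from 31 | CC(=O)O[C@H](/C=C/[C@H]2O[C@@H]2C)[C@H](C)[C@H](O[Si](C)(C)C(C)(C)C)C[C@H](OC)/C=C\[C@@]1(C)O[C@@H]1CC#C[Ag] | intermediate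
33 | C8 iodoalkyne | CC(=O)O[C@H](/C=C/[C@H]2O[C@@H]2C)[C@H](C)[C@H](O[Si](C)(C)C(C)(C)C)C[C@H](OC)/C=C\[C@@]1(C)O[C@@H]1CC#CI | intermediate
34 | (8Z)-vinyl iodide acetate | CC(=O)O[C@H](/C=C/[C@H]2O[C@@H]2C)[C@H](C)[C@H](O[Si](C)(C)C(C)(C)C)C[C@H](OC)/C=C\[C@@]1(C)O[C@@H]1C/C=C\I | intermediate
35 | (1E,3R,4S,5R,7S,8Z)-5-[(tert-butyldimethylsilyl)oxy]-9-{(2R,3R)-3-[(2Z)-3-iodoprop-2-en-1-yl]-2-methyloxiran-2-yl}-7-methoxy-4-methyl-1-[(2R,3R)-3-methyloxiran-2-yl]nona-1,8-dien-3-ol (fragment BC) | O[C@H](/C=C/[C@H]2O[C@@H]2C)[C@H](C)[C@H](O[Si](C)(C)C(C)(C)C)C[C@H](OC)/C=C\[C@@]1(C)O[C@@H]1C/C=C\I | intermediate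
36 | prop-2-yn-1-ol | C#CCO | starting material
37 | bromomagnesium prop-2-yn-1-olate | C#CCO[Mg]Br | intermediate
38 | 4-methyl-2,5-dihydro-1,2-oxamagnesole | CC1=C[Mg]OC1 | intermediate
39 | (2Z)-3-iodo-2-methylprop-2-en-1-ol | I/C=C(/C)CO | intermediate
40 | dilithio species from 39 | [Li]/C=C(/C)CO[Li] | intermediate
41 | (2Z)-2-methyl-3-(tributylstannyl)prop-2-en-1-ol | CCCC[Sn](CCCC)(CCCC)/C=C(/C)CO | intermediate
42 | (2Z)-2-methyl-3-(tributylstannyl)prop-2-enal | CCCC[Sn](CCCC)(CCCC)/C=C(/C)C=O | intermediate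
43 | (4R)-4-benzyl-3-propanoyl-1,3-oxazolidin-2-one | CCC(=O)N1[C@H](Cc2ccccc2)COC1=O | starting material
44 | dibutylboron Z-enolate of 43 | CCCCB(CCCC)O/C(=C\C)N1[C@H](Cc2ccccc2)COC1=O | intermediate
45 | dibutylboron aldolate of 46 | CCCC[Sn](CCCC)(CCCC)/C=C(/C)[C@H](OB(CCCC)CCCC)[C@@H](C)C(=O)N1[C@H](Cc2ccccc2)COC1=O | intermediate
46 | (4R)-4-benzyl-3-[(2R,3R,4Z)-3-hydroxy-2,4-dimethyl-5-(tributylstannyl)pent-4-enoyl]-1,3-oxazolidin-2-one | CCCC[Sn](CCCC)(CCCC)/C=C(/C)[C@H](O)[C@@H](C)C(=O)N1[C@H](Cc2ccccc2)COC1=O | intermediate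
47 | triethylsilyl ether of 46 | CCCC[Sn](CCCC)(CCCC)/C=C(/C)[C@H](O[Si](CC)(CC)CC)[C@@H](C)C(=O)N1[C@H](Cc2ccccc2)COC1=O | intermediate
48 | (2S,3R,4Z)-2,4-dimethyl-3-[(triethylsilyl)oxy]-5-(tributylstannyl)pent-4-en-1-ol | CCCC[Sn](CCCC)(CCCC)/C=C(/C)[C@H](O[Si](CC)(CC)CC)[C@@H](C)CO | intermediate
49 | (2R,3R,4Z)-2,4-dimethyl-3-[(triethylsilyl)oxy]-5-(tributylstannyl)pent-4-enal | CCCC[Sn](CCCC)(CCCC)/C=C(/C)[C@H](O[Si](CC)(CC)CC)[C@@H](C)C=O | intermediate
50 | methyl 2-[bis(2,2,2-trifluoroethoxy)phosphoryl]propanoate | COC(=O)C(C)P(=O)(OCC(F)(F)F)OCC(F)(F)F | starting material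
51 | potassium carbanion of 50 | [K+].COC(=O)[C-](C)P(=O)(OCC(F)(F)F)OCC(F)(F)F | intermediate
52 | methyl (2Z,4S,5R,6Z)-2,4,6-trimethyl-5-[(triethylsilyl)oxy]-7-(tributylstannyl)hepta-2,6-dienoate | CCCC[Sn](CCCC)(CCCC)/C=C(/C)[C@H](O[Si](CC)(CC)CC)[C@@H](C)/C=C(/C)C(=O)OC | intermediate
53 | trimethylstannyl ester of 54 | CCCC[Sn](CCCC)(CCCC)/C=C(/C)[C@H](O[Si](CC)(CC)CC)[C@@H](C)/C=C(/C)C(=O)O[Sn](C)(C)C | intermediate
54 | (2Z,4S,5R,6Z)-2,4,6-trimethyl-5-[(triethylsilyl)oxy]-7-(tributylstannyl)hepta-2,6-dienoic acid (fragment A) | CCCC[Sn](CCCC)(CCCC)/C=C(/C)[C@H](O[Si](CC)(CC)CC)[C@@H](C)/C=C(/C)C(=O)O | intermediate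
55 | 2,4,6-trichlorobenzoic mixed anhydride of 54 | CCCC[Sn](CCCC)(CCCC)/C=C(/C)[C@H](O[Si](CC)(CC)CC)[C@@H](C)/C=C(/C)C(=O)OC(=O)c1c(Cl)cc(Cl)cc1Cl | intermediate
56 | seco-ester of 54 and 35 (stannane/iodide) | CCCC[Sn](CCCC)(CCCC)/C=C(/C)[C@H](O[Si](CC)(CC)CC)[C@@H](C)/C=C(/C)C(=O)O[C@H](/C=C/[C@H]2O[C@@H]2C)[C@H](C)[C@H](O[Si](C)(C)C(C)(C)C)C[C@H](OC)/C=C\[C@@]1(C)O[C@@H]1C/C=C\I | intermediate
57 | vinylcopper species from 56 | [Cu]/C=C(/C)[C@H](O[Si](CC)(CC)CC)[C@@H](C)/C=C(/C)C(=O)O[C@H](/C=C/[C@H]2O[C@@H]2C)[C@H](C)[C@H](O[Si](C)(C)C(C)(C)C)C[C@H](OC)/C=C\[C@@]1(C)O[C@@H]1C/C=C\I | intermediate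
58 | macrolactone with 5-OSiEt3 and 17-OSiMe2t-Bu (5R) | CO[C@@H]1/C=C\[C@@]2(C)O[C@@H]2C/C=C\C=C(\C)[C@H](O[Si](CC)(CC)CC)[C@@H](C)/C=C(/C)C(=O)O[C@H](/C=C/[C@H]2O[C@@H]2C)[C@H](C)[C@H](O[Si](C)(C)C(C)(C)C)C1 | intermediate
59 | macrocyclic 5,17-diol (5R) | CO[C@@H]1/C=C\[C@@]2(C)O[C@@H]2C/C=C\C=C(\C)[C@H](O)[C@@H](C)/C=C(/C)C(=O)O[C@H](/C=C/[C@H]2O[C@@H]2C)[C@H](C)[C@H](O)C1 | intermediate
60 | CNP0173711.1 | CO[C@@H]1/C=C\[C@@]2(C)O[C@@H]2C/C=C\C=C(\C)C(=O)[C@@H](C)/C=C(/C)C(=O)O[C@H](/C=C/[C@H]2O[C@@H]2C)[C@H](C)[C@H](O)C1 | target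

**Totals**
Total step count: 33.
Longest linear sequence: 19 steps (steps 1–6, 12–20, 30–33; from 1 and 2 through 13, 35 and 56 to 60). Fragment B adds 5 steps (7–11) and fragment A adds 9 steps (21–29).

**Three steps most likely to fail, with fallbacks**

Step 12 (acetylide opening of the β-silyloxy lactone: enolisation with loss of the silyloxy group, or a lactol that resists acylation in step 13). The fallback sets out from 13 and returns at 26. Lactone 13 is opened with MeNHOMe·HCl and AlMe3 (CH2Cl2, 0 °C) to the hydroxy Weinreb amide F1. F1 is silylated at once (Et3SiOTf, 2,6-lutidine, −78 °C) to the triethylsilyl ether F2. F2 takes up lithium acetylide 24 (THF, −78 → 0 °C) in a Weinreb ketone synthesis to give the silyl-protected ynone F3. Buffered HF·pyridine (pyridine/THF, 0 °C) removes the secondary SiEt3 group selectively and delivers 26.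

Step 31 (copper-mediated macrocyclisation to a strained (6Z,8Z)-diene at high dilution, where slow transmetalation may lead to protodestannylation or dimers). The fallback sets out from 54 and 35 and returns at 58, moving the ring closure to the ester bond. Acid 54 and iodide 35 are joined intermolecularly by Stille coupling (Pd2(dba)3 as source of zerovalent palladium, AsPh3, NMP, rt; the arsine-ligated catalyst adds to the vinyl iodide much faster than it ionises vinyl epoxides) to give the seco acid F4. F4 is activated with 2,4,6-trichlorobenzoyl chloride and Et3N as the mixed anhydride F5, which is added slowly to DMAP in toluene (0.001 M, rt) for Yamaguchi macrolactonisation to 58.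

Step 33 (MnO2 may be sluggish on the hindered dienylic C5 carbinol, and long reaction times risk C4 epimerisation). The fallback sets out from 58 and returns at 60, replacing chemoselective oxidation by protecting-group differentiation. Buffered HF·pyridine (pyridine/THF, 0 °C) cleaves only the allylic SiEt3 ether to give the C5 alcohol F6. Dess–Martin periodinane with NaHCO3 (CH2Cl2, 0 °C) oxidises F6 to the silyl-protected dienone F7. (Me2N)3S[Me3SiF2] in DMF/H2O at 0 °C then removes the C17 silyl group to give 60.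

**Further compounds**
F1 | step 12 | (3R,4S,5R,6E,8E)-3-[(tert-butyldimethylsilyl)oxy]-5-hydroxy-N-methoxy-N,4-dimethyldeca-6,8-dienamide | O[C@H](/C=C/C=C/C)[C@H](C)[C@H](O[Si](C)(C)C(C)(C)C)CC(=O)N(C)OC
F2 | step 12 | (3R,4R,5R,6E,8E)-3-[(tert-butyldimethylsilyl)oxy]-N-methoxy-N,4-dimethyl-5-[(triethylsilyl)oxy]deca-6,8-dienamide | CC[Si](CC)(CC)O[C@H](/C=C/C=C/C)[C@H](C)[C@H](O[Si](C)(C)C(C)(C)C)CC(=O)N(C)OC
F3 | step 12 | (5R,6R,7R,8E,10E)-5-[(tert-butyldimethylsilyl)oxy]-6-methyl-1-{(2R,3R)-2-methyl-3-[3-(triisopropylsilyl)prop-2-yn-1-yl]oxiran-2-yl}-7-[(triethylsilyl)oxy]dodeca-8,10-dien-1-yn-3-one | CC[Si](CC)(CC)O[C@H](/C=C/C=C/C)[C@H](C)[C@H](O[Si](C)(C)C(C)(C)C)CC(=O)C#C[C@@]1(C)O[C@@H]1CC#C[Si](C(C)C)(C(C)C)C(C)C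
F4 | step 31 | seco acid: C7–C8 coupled product of 54 and 35 with free C1 acid and free C19 hydroxyl | O[C@H](/C=C/[C@H]2O[C@@H]2C)[C@H](C)[C@H](O[Si](C)(C)C(C)(C)C)C[C@H](OC)/C=C\[C@@]1(C)O[C@@H]1C/C=C\C=C(\C)[C@H](O[Si](CC)(CC)CC)[C@@H](C)/C=C(/C)C(=O)O
F5 | step 31 | 2,4,6-trichlorobenzoic mixed anhydride of F4 | O[C@H](/C=C/[C@H]2O[C@@H]2C)[C@H](C)[C@H](O[Si](C)(C)C(C)(C)C)C[C@H](OC)/C=C\[C@@]1(C)O[C@@H]1C/C=C\C=C(\C)[C@H](O[Si](CC)(CC)CC)[C@@H](C)/C=C(/C)C(=O)OC(=O)c1c(Cl)cc(Cl)cc1Cl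
F6 | step 33 | macrolactone with free (5R)-hydroxyl and 17-OSiMe2t-Bu | CO[C@@H]1/C=C\[C@@]2(C)O[C@@H]2C/C=C\C=C(\C)[C@H](O)[C@@H](C)/C=C(/C)C(=O)O[C@H](/C=C/[C@H]2O[C@@H]2C)[C@H](C)[C@H](O[Si](C)(C)C(C)(C)C)C1
F7 | step 33 | 17-O-(tert-butyldimethylsilyl) ether of the target | CO[C@@H]1/C=C\[C@@]2(C)O[C@@H]2C/C=C\C=C(\C)C(=O)[C@@H](C)/C=C(/C)C(=O)O[C@H](/C=C/[C@H]2O[C@@H]2C)[C@H](C)[C@H](O[Si](C)(C)C(C)(C)C)C1
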